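| setting | ash | birch | flask |
|---|---|---|---|
| substrate | 28 mM | 44 mM | 20 mM |
| gas phase | 0.93 mM (held) | 0.93 mM (held) | 0.93 mM (held) |
| remark | run made earlier | run made earlier |  |
| time |  |  | 8.0 min |

| ash: time / min | ash: target / % | birch: time / min | birch: target / % |
|---|---|---|---|
| 0.500 | 11.2 | 1.33 | 19.0 |
| 1.50 | 30.9 | 2.50 | 32.9 |
| 3.00 | 47.2 | 4.00 | 42.8 |
| 4.00 | 52.2 | 5.00 | 47.9 |
| 6.00 | 56.0 | 6.00 | 50.5 |
| 8.00 | 57.2 | 8.00 | 56.7 |

(each reading ± 1 percentage point)

- target at 8.0 min, in percent of the substrate charged
- concentration of dissolved gas in solution at 8.0 min, in percent of saturation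

- at the start none of the gas phase is in solution

1. It is impossible for target to outrun, for long, the gas entering solution. The ash run opens at 6.27 mM min⁻¹ of target and the birch run at 6.29 mM min⁻¹, practically the same rate from different charges of substrate. Gas entry therefore looks like the rate-limiting step of those openings, and this reading is taken as the gas ceiling, the rate at which gas enters a solution holding none.

2. Entry falls as the solution fills. With gas held and dissolved gas near balance, the fractional gap below saturation is therefore gas use divided by the ceiling.

3. Two extreme flasks can be solved at once. A finished flask uses no gas and stands at 100% of saturation, while a flask using gas at the ceiling has a gap of 100%. The real flask lies between them.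

4. To place it, the ash run gained 1.2 percentage points of target over its last 2.00 min, a small gain that carries the scatter. On the flask's charge, that gain means a gas use of 0.120 mM min⁻¹ and a fractional gap below saturation of 1.91%. This reckoning therefore gives about 98.1% of saturation, and about 57.0% target from the last readings of both runs.

5. The forecast differs slightly, with 56% target and 99% of saturation: “With substrate nearly gone, gas demand is tiny compared with transfer capacity”.

6. The flask gives 57.2% target and 92.3% of saturation.

    gas phase ⇌ dissolved gas, rate k1*(csat - [dissolved gas]) (kL = 0.140 s⁻¹)
    substrate + dissolved gas → target (k = 39.0 M⁻¹ s⁻¹)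
    substrate ⇌ dormant form (K = 2.30, k = 0.0120 s⁻¹)
    target ⇌ isomer of the product (K = 17.0, k = 0.00130 s⁻¹)

7. The reckoned gap of 1.91% stands below the flask's 7.69%. By the constants, gas enters a solution holding none at 7.81 mM min⁻¹, so the flask's gap means a gas use of 0.601 mM min⁻¹, and its substrate and dissolved gas at 8.00 min react at 0.585 mM min⁻¹. Read at 3.0 min, the same flask holds 52.5% target and 0.696 mM dissolved gas. Its gap of 25.2% means a gas use of 1.97 mM min⁻¹, and its substrate and dissolved gas react at 1.88 mM min⁻¹.

The numbers in the tables were generated by integration with made-up constants; scatter was added.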